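Ring C of the flavan unit is closed last, through the aryl ether bond O-1–C-8a. Until then ring A is a 5-fluororesorcinol: with fluorine on C-8a, C-6 is the only carbon between two oxygens and C-4a and C-8 are equivalent, so the chalcane unit (from (+)-catechin, C-2 inverted) and the C-4–C-3–C-2 chain are attached without C-6/C-8 ambiguity. In the key step the C-2 alkoxide of an open anti 2-benzyloxy-1-ol displaces fluoride at C-8a (intramolecular SNAr, activated by the meta oxygens on C-5 and C-7 and the ortho bromine), giving the 2,3-trans flavan with C-2 untouched. Hydrogenolysis then removes all protecting groups and the blocking halogens.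

Key step: step 10

Remark (numbering): the flavan unit uses flavan numbering (O-1, C-2, C-3, C-4, C-4a, C-5 to C-8, C-8a; rings A, B, C). In the chalcane unit ring D is the phloroglucinol ring, ring E the catechol ring, and the chain is Cα (diaryl CH), Cβ (CHOH), Cγ (CH2).

Remark (abbreviation): ArF = 2,4-bis(benzyloxy)-5-bromo-6-fluoro-3-[(1R,2S)-2-(benzyloxy)-1-(2,2-diphenyl-1,3-benzodioxol-5-yl)-3-[2,4,6-tris(benzyloxy)-3,5-dichlorophenyl]propyl]phenyl, i.e. ring A before closure, attached through the future C-4a.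

Remark (assumption): compounds 1, 3, 9 and 13 are taken as commercial.

Step 1
Reactants: 1 (+)-catechin
Product: 2 6,8-dichloro-(+)-catechin
Conditions: NCS (2.1 equiv), THF, 0 °C
Reagents that add atoms: N-chlorosuccinimide, O=C1CCC(=O)N1Cl
Why: Electrophilic aromatic chlorination should go to the two free carbons of the phloroglucinol-type ring A, which is far more nucleophilic than catechol ring B; the chlorines later stop this ring from acting as a carbon nucleophile and are removed in step 11; no stereocentre is touched.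

Step 2
Reactants: 3 5-fluororesorcinol
Product: 4 4,6-dibromo-5-fluorobenzene-1,3-diol
Conditions: NBS (2.05 equiv), MeCN, 0 °C
Reagents that add atoms: N-bromosuccinimide, O=C1CCC(=O)N1Br
Why: Electrophilic aromatic bromination of a resorcinol goes para to one hydroxyl and ortho to the other (positions 4 and 6, as in the 4,6-dihalogenation of 5-alkylresorcinols), leaving only the carbon between the two hydroxyls free.

Step 3
Reactants: 2 6,8-dichloro-(+)-catechin; 4 4,6-dibromo-5-fluorobenzene-1,3-diol (4 equiv)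
Product: 6 chalcane adduct (1R,2S)-1-(3,5-dibromo-4-fluoro-2,6-dihydroxyphenyl)-3-(3,5-dichloro-2,4,6-trihydroxyphenyl)-1-(3,4-dihydroxyphenyl)propan-2-ol, via quinone methide 5 (not isolated)
Conditions: aq. NaOH (pH ca. 11), under nitrogen, 40 °C; then AcOH
Reagents that add atoms: none
Why: Base opens ring C (the ring-B 4'-phenoxide pushes out the dichlorinated ring-A phenoxide) to the para-quinone methide 5, which is C-alkylated by the phenolate of 4 at its only free carbon (phenolate addition to a quinone methide, as in base-mediated flavan-3-ol/phloroglucinol adduct formation); Cα should be set by attack anti to the CH2-aryl group of Cβ in the allylic-strain-minimised conformer, i.e. on the face opposite the departed tethered phenoxide (overall inversion at the former C-2), giving (1R).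

Step 4
Reactants: 6 chalcane adduct
Product: 7 ring-E diphenylmethylene ketal of 6
Conditions: Ph2CCl2 (1.5 equiv), K2CO3, MeCN, under nitrogen, rt; aq. NH4Cl
Reagents that add atoms: dichlorodiphenylmethane, ClC(Cl)(c1ccccc1)c1ccccc1
Why: Ketalisation of a catechol with dichlorodiphenylmethane: only the ortho-dihydroxy ring E can close the five-membered 2,2-diphenyl-1,3-benzodioxole, whereas an isolated phenol gives at most a hydrolytically labile aryl chlorodiphenylmethyl ether that reverts on aqueous work-up; the ketal should survive every later base and organometallic step and falls with the benzyl ethers in step 11.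

Step 5
Reactants: 7 ring-E diphenylmethylene ketal
Product: 8 hexa-O-benzyl ether of 7 (ArF–Br, bromine on the future C-4a)
Conditions: NaH, BnBr, Bu4NI (cat.), DMF, 0 °C to rt
Reagents that add atoms: benzyl bromide, BrCc1ccccc1
Why: Williamson etherification of the five remaining phenols and the secondary alcohol; benzyl ethers should survive the organometallic, hydride and amide-base steps and all fall in step 11.

Step 6
Reactants: 8 hexa-O-benzyl ether (ArF–Br); 9 methyl (2S)-oxirane-2-carboxylate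
Product: 11 methyl (2S)-2-hydroxy-3-ArF-propanoate, via arylmagnesium chloride 10 (not isolated)
Conditions: i-PrMgCl·LiCl (1.1 equiv), THF, −15 °C; then CuI (20 mol %), 9, −30 to 0 °C; aq. NH4Cl
Reagents that add atoms: none
Why: Bromine–magnesium exchange at one of the two equivalent C–Br bonds (activated by ortho fluorine and ortho benzyloxy, aryl chlorides inert) followed by copper-catalysed SN2 opening of the glycidic ester at its terminal carbon (known for glycidates and aryl Grignard reagents); the C-3 stereocentre comes unchanged from 9.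

Step 7
Reactants: 11 methyl (2S)-2-hydroxy-3-ArF-propanoate
Product: 12 methyl (2S)-2-(benzyloxy)-3-ArF-propanoate
Conditions: BnBr, Ag2O, CH2Cl2, rt, dark
Reagents that add atoms: benzyl bromide, BrCc1ccccc1
Why: Silver-oxide-mediated O-benzylation is neutral, so the α-stereocentre of the hydroxy ester should not epimerise; this ether is what later prevents closure of a five-membered ring.

Step 8
Reactants: 12 methyl (2S)-2-(benzyloxy)-3-ArF-propanoate; 13 4-bromo-1,2-bis(benzyloxy)benzene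
Product: 16 ketone (2S)-2-(benzyloxy)-1-[3,4-bis(benzyloxy)phenyl]-3-ArF-propan-1-one, via Weinreb amide 14 (not isolated), via arylmagnesium bromide 15 (not isolated)
Conditions: MeN(OMe)MgCl (preformed from MeNHOMe·HCl and i-PrMgCl), THF, −20 °C; then 15 (from 13, Mg, THF), 0 °C to rt; aq. NH4Cl
Reagents that add atoms: none
Why: Magnesium-amide aminolysis of the ester to the Weinreb amide and Grignard acylation in the same flask, which stops at the ketone through the chelated tetrahedral intermediate; the amide is preformed so that no free i-PrMgCl can exchange the remaining aryl bromide, and no enolising base is used, so the α-benzyloxy centre is kept.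

Step 9
Reactants: 16 ketone
Product: 17 anti alcohol (1R,2S)-2-(benzyloxy)-1-[3,4-bis(benzyloxy)phenyl]-3-ArF-propan-1-ol
Conditions: Zn(BH4)2, Et2O, −20 °C; aq. NH4Cl
Reagents that add atoms: none
Why: Cram-chelate reduction: zinc bridges the carbonyl and the α-benzyloxy oxygen and hydride enters from the side of the α-hydrogen, which should give the 1,2-anti alcohol, i.e. (R) at the future C-2 next to (S) at C-3.

Step 10
Reactants: 17 anti alcohol
Product: 19 (2R,3S)-3,5,7-tris(benzyloxy)-2-[3,4-bis(benzyloxy)phenyl]-8-bromo-6-[(1R,2S)-2-(benzyloxy)-1-(2,2-diphenyl-1,3-benzodioxol-5-yl)-3-[2,4,6-tris(benzyloxy)-3,5-dichlorophenyl]propyl]chromane, via potassium alkoxide 18 (not isolated)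
Conditions: KN(SiMe3)2 (1.2 equiv), 18-crown-6, THF, 0 to 65 °C
Reagents that add atoms: none
Why: The crown-ether-separated alkoxide 18 adds to C-8a to give a Meisenheimer adduct whose charge rests on C-4a, C-6 and C-8 and never on the oxygen-bearing C-5 and C-7, and loss of fluoride re-aromatises ring A (addition–elimination SNAr). The closest known reaction is the alkoxide/fluoroarene pyran annulation used to build flavan-3-ols. Ring C closes in the 6-exo-trig mode (attack on C-8a of the C-8a=C-8 bond). No stereocentre is formed: the C-2–O and C-3–O bonds are not broken, so the anti (2R,3S) array from steps 6 and 9 becomes the 2,3-trans ring with retention. The step needs selectivity for the C-2 oxygen and for C-8a: the C-3 oxygen is benzylated, so no five-membered ring can close; C-8a carries the only fluorine; the C-8 bromine is out of reach. The meta benzyloxy groups at C-5 and C-7 and the ortho bromine should make the otherwise electron-rich ring electrophilic enough.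

Step 11
Reactants: 19 protected bromodichloro flavan–chalcane
Product: 20 the target gambiriin (chalcane–flavan dimer)
Conditions: hydrogen (3 atm), Pd(OH)2/C, NaOAc (3.3 equiv), THF–MeOH, rt
Reagents that add atoms: none
Why: Hydrogenolysis of the nine benzyl ethers and of the diphenylmethylene ketal with concurrent hydrodehalogenation of the aryl bromide and the two aryl chlorides; NaOAc traps HBr and HCl so that the acid-sensitive flavan-3-ol and the diarylmethine centre should not epimerise, and it does not slow O-benzyl cleavage as an amine base could.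

Compound list
1 | (+)-catechin, (2R,3S)-2-(3,4-dihydroxyphenyl)chromane-3,5,7-triol | O[C@H]1Cc2c(O)cc(O)cc2O[C@@H]1c1ccc(O)c(O)c1 | starting material
2 | 6,8-dichloro-(+)-catechin, (2R,3S)-6,8-dichloro-2-(3,4-dihydroxyphenyl)chromane-3,5,7-triol | O[C@H]1Cc2c(O)c(Cl)c(O)c(Cl)c2O[C@@H]1c1ccc(O)c(O)c1 | intermediate
3 | 5-fluororesorcinol (5-fluorobenzene-1,3-diol) | Oc1cc(O)cc(F)c1 | starting material
4 | 4,6-dibromo-5-fluorobenzene-1,3-diol | Oc1cc(O)c(Br)c(F)c1Br | intermediate
5 | quinone methide, 4-[(2S)-3-(3,5-dichloro-2,4,6-trihydroxyphenyl)-2-hydroxypropylidene]-2-hydroxycyclohexa-2,5-dien-1-one (alkene geometry not fixed) | Oc1c(Cl)c(O)c(C[C@H](O)C=C2C=CC(=O)C(O)=C2)c(O)c1Cl | intermediate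
6 | chalcane adduct (1R,2S)-1-(3,5-dibromo-4-fluoro-2,6-dihydroxyphenyl)-3-(3,5-dichloro-2,4,6-trihydroxyphenyl)-1-(3,4-dihydroxyphenyl)propan-2-ol | Oc1c(Cl)c(O)c(C[C@H](O)[C@H](c2ccc(O)c(O)c2)c2c(O)c(Br)c(F)c(Br)c2O)c(O)c1Cl | intermediate
7 | ring-E diphenylmethylene ketal of 6, (1R,2S)-1-(3,5-dibromo-4-fluoro-2,6-dihydroxyphenyl)-3-(3,5-dichloro-2,4,6-trihydroxyphenyl)-1-(2,2-diphenyl-1,3-benzodioxol-5-yl)propan-2-ol | Oc1c(Cl)c(O)c(C[C@H](O)[C@H](c2ccc3OC(c4ccccc4)(c4ccccc4)Oc3c2)c2c(O)c(Br)c(F)c(Br)c2O)c(O)c1Cl | intermediate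
8 | hexa-O-benzyl ether of 7 (ArF–Br; five phenols and the Cβ hydroxyl benzylated) | c1ccccc1COc1c(Cl)c(OCc2ccccc2)c(C[C@H](OCc2ccccc2)[C@H](c2ccc3OC(c4ccccc4)(c4ccccc4)Oc3c2)c2c(OCc3ccccc3)c(Br)c(F)c(Br)c2OCc2ccccc2)c(OCc2ccccc2)c1Cl | intermediate
9 | methyl (2S)-oxirane-2-carboxylate (methyl (S)-glycidate) | COC(=O)[C@@H]1CO1 | starting material
10 | arylmagnesium chloride ArF–MgCl | c1ccccc1COc1c(Cl)c(OCc2ccccc2)c(C[C@H](OCc2ccccc2)[C@H](c2ccc3OC(c4ccccc4)(c4ccccc4)Oc3c2)c2c(OCc3ccccc3)c(Br)c(F)c([Mg]Cl)c2OCc2ccccc2)c(OCc2ccccc2)c1Cl | intermediate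
11 | methyl (2S)-2-hydroxy-3-ArF-propanoate | c1ccccc1COc1c(Cl)c(OCc2ccccc2)c(C[C@H](OCc2ccccc2)[C@H](c2ccc3OC(c4ccccc4)(c4ccccc4)Oc3c2)c2c(OCc3ccccc3)c(Br)c(F)c(C[C@H](O)C(=O)OC)c2OCc2ccccc2)c(OCc2ccccc2)c1Cl | intermediate
12 | methyl (2S)-2-(benzyloxy)-3-ArF-propanoate | c1ccccc1COc1c(Cl)c(OCc2ccccc2)c(C[C@H](OCc2ccccc2)[C@H](c2ccc3OC(c4ccccc4)(c4ccccc4)Oc3c2)c2c(OCc3ccccc3)c(Br)c(F)c(C[C@H](OCc3ccccc3)C(=O)OC)c2OCc2ccccc2)c(OCc2ccccc2)c1Cl | intermediate
13 | 4-bromo-1,2-bis(benzyloxy)benzene | Brc1ccc(OCc2ccccc2)c(OCc2ccccc2)c1 | starting material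
14 | Weinreb amide (2S)-2-(benzyloxy)-N-methoxy-N-methyl-3-ArF-propanamide | c1ccccc1COc1c(Cl)c(OCc2ccccc2)c(C[C@H](OCc2ccccc2)[C@H](c2ccc3OC(c4ccccc4)(c4ccccc4)Oc3c2)c2c(OCc3ccccc3)c(Br)c(F)c(C[C@H](OCc3ccccc3)C(=O)N(C)OC)c2OCc2ccccc2)c(OCc2ccccc2)c1Cl | intermediate
15 | [3,4-bis(benzyloxy)phenyl]magnesium bromide | Br[Mg]c1ccc(OCc2ccccc2)c(OCc2ccccc2)c1 | intermediate
16 | ketone (2S)-2-(benzyloxy)-1-[3,4-bis(benzyloxy)phenyl]-3-ArF-propan-1-one | c1ccccc1COc1c(Cl)c(OCc2ccccc2)c(C[C@H](OCc2ccccc2)[C@H](c2ccc3OC(c4ccccc4)(c4ccccc4)Oc3c2)c2c(OCc3ccccc3)c(Br)c(F)c(C[C@H](OCc3ccccc3)C(=O)c3ccc(OCc4ccccc4)c(OCc4ccccc4)c3)c2OCc2ccccc2)c(OCc2ccccc2)c1Cl | intermediate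
17 | anti alcohol (1R,2S)-2-(benzyloxy)-1-[3,4-bis(benzyloxy)phenyl]-3-ArF-propan-1-ol | c1ccccc1COc1c(Cl)c(OCc2ccccc2)c(C[C@H](OCc2ccccc2)[C@H](c2ccc3OC(c4ccccc4)(c4ccccc4)Oc3c2)c2c(OCc3ccccc3)c(Br)c(F)c(C[C@H](OCc3ccccc3)[C@@H](c3ccc(OCc4ccccc4)c(OCc4ccccc4)c3)O)c2OCc2ccccc2)c(OCc2ccccc2)c1Cl | intermediate
18 | potassium alkoxide of 17 | c1ccccc1COc1c(Cl)c(OCc2ccccc2)c(C[C@H](OCc2ccccc2)[C@H](c2ccc3OC(c4ccccc4)(c4ccccc4)Oc3c2)c2c(OCc3ccccc3)c(Br)c(F)c(C[C@H](OCc3ccccc3)[C@@H](c3ccc(OCc4ccccc4)c(OCc4ccccc4)c3)[O-])c2OCc2ccccc2)c(OCc2ccccc2)c1Cl.[K+] | intermediate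
19 | (2R,3S)-3,5,7-tris(benzyloxy)-2-[3,4-bis(benzyloxy)phenyl]-8-bromo-6-[(1R,2S)-2-(benzyloxy)-1-(2,2-diphenyl-1,3-benzodioxol-5-yl)-3-[2,4,6-tris(benzyloxy)-3,5-dichlorophenyl]propyl]chromane | c1ccccc1COc1c(Cl)c(OCc2ccccc2)c(C[C@H](OCc2ccccc2)[C@H](c2ccc3OC(c4ccccc4)(c4ccccc4)Oc3c2)c2c(OCc3ccccc3)c(Br)c3c(c2OCc2ccccc2)C[C@H](OCc2ccccc2)[C@@H](c2ccc(OCc4ccccc4)c(OCc4ccccc4)c2)O3)c(OCc2ccccc2)c1Cl | intermediate
20 | the target gambiriin, (2R,3S)-2-(3,4-dihydroxyphenyl)-6-[(1R,2S)-1-(3,4-dihydroxyphenyl)-2-hydroxy-3-(2,4,6-trihydroxyphenyl)propyl]chromane-3,5,7-triol | Oc1cc(O)c(C[C@H](O)[C@H](c2ccc(O)c(O)c2)c2c(O)cc3c(c2O)C[C@H](O)[C@@H](c2ccc(O)c(O)c2)O3)c(O)c1 | target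

Total step count: 11. Longest linear sequence: 10 steps (steps 2 to 11 from 3; equally steps 1 and 3 to 11 from 1).

Steps most likely to fail

Step 3. The halogen-deactivated phenolate of 4 may add too slowly, so that reclosure of ring C with epimerisation at C-2, oxidation of the catecholate, or attack on the wrong face of the quinone methide erodes yield and diastereomeric purity. The fallback sets out from 2 and comes back at 8. Ketalisation of 2 with dichlorodiphenylmethane (K2CO3, MeCN) would give 6,8-dichloro-3',4'-O-(diphenylmethylene)catechin F1, and BnBr with K2CO3 in DMF would benzylate its two phenols to the 5,7-di-O-benzyl ether F2. Boron trifluoride etherate in CH2Cl2/hexafluoroisopropanol at −20 °C should ionise the benzylic C-2–O-1 bond of F2, the cation being stabilised by the para dioxole oxygen. Excess 4 traps the cation in a Friedel–Crafts alkylation at its only free carbon, anti to the CH2-aryl group on the neighbouring carbinol carbon, to give the partly protected chalcane F3. NaH and BnBr then benzylate the four remaining hydroxyls of F3 and give 8.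

Step 10. Fluoride displacement on the electron-rich, fully substituted ring may be too slow, so that prolonged heating with base degrades the benzyl ethers or the diarylmethine unit. The fallback sets out from 17 and comes back at 20. t-BuLi (3 equiv, THF, −78 to 0 °C) deprotonates the alcohol and exchanges the C-8 bromine. Loss of lithium fluoride gives the C-8/C-8a aryne, and intramolecular addition of the alkoxide at C-8a (elimination–addition pathway, six-membered closure enforced by the tether) should give, after protonation at C-8, the 8-unsubstituted protected flavan–chalcane F4. The same bond O-1–C-8a is formed. Hydrogenolysis of F4 under the conditions of step 11 gives 20.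

Step 6. The hindered di-ortho-substituted arylmagnesium species may add to the ester carbonyl of 9 instead of opening the epoxide, may open it too slowly, or may lose magnesium fluoride chloride to an aryne on warming. The fallback sets out from 8 and comes back at 16. Bromine–lithium exchange of 8 with n-BuLi (THF, −78 °C) and opening of tert-butyldimethyl[(2S)-oxiran-2-ylmethoxy]silane, which has no competing carbonyl, promoted by boron trifluoride etherate at −78 °C, would give the secondary alcohol F5. NaH/BnBr gives the benzyl ether F6, Bu4NF the primary alcohol F7, and Dess–Martin periodinane the aldehyde F8. Addition of 15 gives the carbinol F9 (either configuration at the new centre serves), and a second Dess–Martin oxidation gives ketone 16.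

Further compounds
F1 | step 3 | (2R,3S)-6,8-dichloro-2-(2,2-diphenyl-1,3-benzodioxol-5-yl)chromane-3,5,7-triol | O[C@H]1Cc2c(O)c(Cl)c(O)c(Cl)c2O[C@@H]1c1ccc2OC(c3ccccc3)(c3ccccc3)Oc2c1
F2 | step 3 | (2R,3S)-5,7-bis(benzyloxy)-6,8-dichloro-2-(2,2-diphenyl-1,3-benzodioxol-5-yl)chroman-3-ol | O[C@H]1Cc2c(OCc3ccccc3)c(Cl)c(OCc3ccccc3)c(Cl)c2O[C@@H]1c1ccc2OC(c3ccccc3)(c3ccccc3)Oc2c1
F3 | step 3 | (1R,2S)-3-[2,4-bis(benzyloxy)-3,5-dichloro-6-hydroxyphenyl]-1-(3,5-dibromo-4-fluoro-2,6-dihydroxyphenyl)-1-(2,2-diphenyl-1,3-benzodioxol-5-yl)propan-2-ol | c1ccccc1COc1c(Cl)c(O)c(C[C@H](O)[C@H](c2ccc3OC(c4ccccc4)(c4ccccc4)Oc3c2)c2c(O)c(Br)c(F)c(Br)c2O)c(OCc2ccccc2)c1Cl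
F4 | step 10 | 8-unsubstituted analogue of 19 (hydrogen in place of bromine at C-8) | c1ccccc1COc1c(Cl)c(OCc2ccccc2)c(C[C@H](OCc2ccccc2)[C@H](c2ccc3OC(c4ccccc4)(c4ccccc4)Oc3c2)c2c(OCc3ccccc3)cc3c(c2OCc2ccccc2)C[C@H](OCc2ccccc2)[C@@H](c2ccc(OCc4ccccc4)c(OCc4ccccc4)c2)O3)c(OCc2ccccc2)c1Cl
F5 | step 6 | (2S)-1-ArF-3-[(tert-butyldimethylsilyl)oxy]propan-2-ol | c1ccccc1COc1c(Cl)c(OCc2ccccc2)c(C[C@H](OCc2ccccc2)[C@H](c2ccc3OC(c4ccccc4)(c4ccccc4)Oc3c2)c2c(OCc3ccccc3)c(Br)c(F)c(C[C@H](O)CO[Si](C)(C)C(C)(C)C)c2OCc2ccccc2)c(OCc2ccccc2)c1Cl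
F6 | step 6 | [(2S)-3-ArF-2-(benzyloxy)propoxy](tert-butyl)dimethylsilane | c1ccccc1COc1c(Cl)c(OCc2ccccc2)c(C[C@H](OCc2ccccc2)[C@H](c2ccc3OC(c4ccccc4)(c4ccccc4)Oc3c2)c2c(OCc3ccccc3)c(Br)c(F)c(C[C@H](OCc3ccccc3)CO[Si](C)(C)C(C)(C)C)c2OCc2ccccc2)c(OCc2ccccc2)c1Cl
F7 | step 6 | (2S)-3-ArF-2-(benzyloxy)propan-1-ol | c1ccccc1COc1c(Cl)c(OCc2ccccc2)c(C[C@H](OCc2ccccc2)[C@H](c2ccc3OC(c4ccccc4)(c4ccccc4)Oc3c2)c2c(OCc3ccccc3)c(Br)c(F)c(C[C@H](OCc3ccccc3)CO)c2OCc2ccccc2)c(OCc2ccccc2)c1Cl
F8 | step 6 | (2S)-3-ArF-2-(benzyloxy)propanal | c1ccccc1COc1c(Cl)c(OCc2ccccc2)c(C[C@H](OCc2ccccc2)[C@H](c2ccc3OC(c4ccccc4)(c4ccccc4)Oc3c2)c2c(OCc3ccccc3)c(Br)c(F)c(C[C@H](OCc3ccccc3)C=O)c2OCc2ccccc2)c(OCc2ccccc2)c1Cl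
F9 | step 6 | (2S)-2-(benzyloxy)-1-[3,4-bis(benzyloxy)phenyl]-3-ArF-propan-1-ol, mixture at the carbinol carbon | c1ccccc1COc1c(Cl)c(OCc2ccccc2)c(C[C@H](OCc2ccccc2)[C@H](c2ccc3OC(c4ccccc4)(c4ccccc4)Oc3c2)c2c(OCc3ccccc3)c(Br)c(F)c(C[C@H](OCc3ccccc3)C(O)c3ccc(OCc4ccccc4)c(OCc4ccccc4)c3)c2OCc2ccccc2)c(OCc2ccccc2)c1Cl
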